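The substrate charge of a flask is one fixed number, whatever then happens to the substrate, so I counted product, and reagent too, in fractions of that charge.

| flask | substrate | reagent | remark | time |
|---|---|---|---|---|
| north | 8 mM (fed, over 80 s) | 13 mM | run made earlier |  |
| south | 8 mM (fed, over 80 s) | 38 mM | run made earlier |  |
| dusk | 8.0 mM (fed, over 80 s) | 19.0 mM |  | 5.0 min |
| summer | 12 mM (fed, over 80 s) | 19.0 mM |  | 5.0 min |
| spring | 20 mM (fed, over 80 s) | 19.0 mM |  | 5.0 min |
| dawn | 30 mM (fed, over 80 s) | 19.0 mM |  | 5.0 min |

| run | time / s | product / % | substrate / % |
|---|---|---|---|
| north | 10.0 | 10.1 | 2.3 |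
| north | 25.0 | 29.4 | 1.9 |
| north | 50.0 | 59.2 | 0.9 |
| north | 80.0 | 92.7 | 4.7 |
| north | 120 | 96.8 | 0 |
| south | 10.0 | 11.6 | 0.1 |
| south | 25.0 | 30.5 | 0 |
| south | 50.0 | 61.3 | 1.9 |
| south | 80.0 | 98.3 | 2.8 |
| south | 120 | 99.2 | 0.2 |

(each reading ± 1 percentage point)

- the analysis behind the earlier runs scatters by 1 percentage point, standard deviation
- "hardly changes" means that all values lie within two and a half points (for a concentration: within two and a half percent of the largest)
- percentages count the whole charge, also what has not yet gone in

- [product] at the end for dusk, summer, spring, dawn, in this order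
- the course of these numbers from the first flask to the last (falls all the way / hardly changes / rises all the way / rises, then falls / falls, then rises)

1. At 50.0 s north had received 62.5% of its feed and read 59.2% product. The reaction kept pace with the feed, so I dropped time from the reckoning and kept two amounts: the reagent charge and the substrate charge.

2. Two reagent per product would allow north 81.2%, but it read 96.8%, so I took one to one.

3. Reagent charge over substrate charge is 63.3% for dawn. This ratio, the largest fraction of the substrate charge that can become product at one to one, is my reagent ceiling.

4. Dusk at 238% and summer at 158% lie above the whole charge, so substrate is the limiting reagent there. In spring, at 95.0%, and in dawn, the reagent charge is less than the substrate charge, so my ceiling for product in both was 19.0 mM.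

5. The forecast gave 7.9 mM, 11.7 mM, 18 mM and 18.7 mM, course rises all the way, saying “reagent runs short, capping product near 19 mM”.

The flasks gave 7.82 mM, 11.7 mM, 18.4 mM and 18.7 mM, course rises all the way.

    reagent + intermediate B → intermediate C (k = 0.660 M⁻¹ s⁻¹)
    substrate → intermediate A (k = 0.0190 s⁻¹)
    substrate + reagent → product (k = 55.0 M⁻¹ s⁻¹)
    reagent + intermediate A → intermediate B (k = 4.60 M⁻¹ s⁻¹)
    intermediate C ⇌ intermediate D (K = 0.810, k = 0.0180 s⁻¹)

Dawn stopped at 18.7 mM because the reagent level fell: the run with reagent held level gave 29.5 mM, and such a run is what would have made the forecast's 18.7 mM wrong. In the real dawn flask, reagent stood at 0.00571% of its charge at 1.33 min, with 26.7% substrate still present. That substrate passed into intermediate A, which reached 36.3%, while product stayed at 62.3%, under the ceiling of 63.3%. In spring the ceiling of 95.0% stood 3 percentage points above the 92.0% product, with reagent down to 0.297% of its own charge.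

(All runs are simulated for substances that don't exist; noise was put on by code.)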